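**Retrosynthetic overview**

1. Target ⇐ keto lactone in which the carboxyl group and the benzylic carbon of the two-carbon arm are tied as a cis-fused six-membered lactone (ring C). An E1 opening of ring C releases CO2H and the E-styryl group together, and base then settles the two α-centres of the cyclopentanone.
2. Rings A (cyclopentane), B (cyclohexene) and C ⇐ transannular Diels–Alder reaction of a 13-membered (E,E,E)-triene lactone. That macrocycle ⇐ acyclic aldehyde/allylic bromide by intramolecular Nozaki–Hiyama allylation, which joins the future ketone carbon to the future ethyl-bearing α-carbon. Order of ring formation: macrocycle, then A + B + C together, then C opened.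
3. Acyclic precursor ⇐ ester of an (E,E)-dienol with (2E,4E)-6-bromo-2-ethylhexa-2,4-dienoic acid. Dienol ⇐ hydrozirconation/Negishi coupling of a methyl alkyne (from methyl (R)-3-hydroxy-2-methylpropanoate) with a vinyl iodide (ethylcupration of the alkyne made from (S)-styrene oxide).
4. Enabling feature: ring B is a Diels–Alder retron (ring alkene, ring-fusion CH–CH bond, quaternary–quaternary bond), and its two quaternary carbons carry the styryl and carboxyl groups cis, so CO2H and the styryl benzylic carbon can be held as lactone ring C. With that tether the three-atom bridge of ring A (methyl-bearing CH, ketone carbon, ethyl-bearing CH) is the second bridge of a macrocyclic triene, and its carbonyl–α-carbon bond is the ring-closing bond.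

Key step: step 15

Assumption: the arrangement found in the target, with each α-alkyl group of the cyclopentanone trans to its ring-fusion neighbour, is taken to be the thermodynamically preferred one, so that base equilibration fixes the ethyl-bearing centre.

**Route**

Step 1
Reactants: 1 methyl (R)-3-hydroxy-2-methylpropanoate
Product: 2 methyl (R)-3-[(tert-butyldimethylsilyl)oxy]-2-methylpropanoate
Conditions: TBSCl, imidazole, DMF, 0 °C to rt
Reagents that add atoms: TBSCl, CC(C)(C)[Si](C)(C)Cl
Why: Imidazole-promoted silylation of the primary alcohol should proceed without touching the α-stereocentre.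

Step 2
Reactants: 2 methyl (R)-3-[(tert-butyldimethylsilyl)oxy]-2-methylpropanoate
Product: 3 (R)-3-[(tert-butyldimethylsilyl)oxy]-2-methylpropanal
Conditions: i-Bu2AlH (1.05 equiv), CH2Cl2, −78 °C; then aq. sodium potassium tartrate
Reagents that add atoms: none
Why: Low-temperature hydride reduction of the ester should stop at the aldehyde through the stable tetrahedral aluminate, with the α-stereocentre retained.

Step 3
Reactants: 3 (R)-3-[(tert-butyldimethylsilyl)oxy]-2-methylpropanal
Product: 4 (S)-tert-butyl[(4,4-dibromo-2-methylbut-3-en-1-yl)oxy]dimethylsilane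
Conditions: CBr4, PPh3, Zn dust, CH2Cl2, 0 °C to rt
Reagents that add atoms: CBr4, BrC(Br)(Br)Br
Why: Corey–Fuchs dibromo-olefination (zinc variant) runs under near-neutral conditions, so the aldehyde should be homologated without epimerization.

Step 4
Reactants: 4 (S)-tert-butyl[(4,4-dibromo-2-methylbut-3-en-1-yl)oxy]dimethylsilane
Product: 6 (S)-tert-butyldimethyl[(2-methylpent-3-yn-1-yl)oxy]silane, via lithium alkynide 5 (not isolated)
Conditions: n-BuLi (2.1 equiv), THF, −78 to 0 °C; then MeI, −78 °C to rt
Reagents that add atoms: MeI, CI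
Why: In the second stage of the Corey–Fuchs sequence, bromine–lithium exchange and 1,2-shift should give the lithium alkynide, which is C-methylated by iodomethane.

Step 5
Reactants: 7 (S)-2-phenyloxirane
Product: 8 (R)-1-phenylbut-3-yn-1-ol
Conditions: lithium acetylide–ethylenediamine complex, DMSO, 15 °C to rt; then H2O
Reagents that add atoms: lithium acetylide (ethylenediamine complex), [Li]C#C
Why: SN2 opening of the epoxide at its unhindered CH2 terminus leaves the benzylic C–O stereocentre untouched, so the (S)-epoxide should give the (R)-homopropargylic alcohol.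

Step 6
Reactants: 8 (R)-1-phenylbut-3-yn-1-ol
Product: 9 (R)-triethyl[(1-phenylbut-3-yn-1-yl)oxy]silane
Conditions: TESCl, imidazole, CH2Cl2, 0 °C
Reagents that add atoms: TESCl, CC[Si](CC)(CC)Cl
Why: Standard silylation gives a bulky, non-chelating ether that is stable to organocopper and organozinc reagents and is more acid-labile than the primary TBS ether used later.

Step 7
Reactants: 9 (R)-triethyl[(1-phenylbut-3-yn-1-yl)oxy]silane
Product: 11 (R,E)-triethyl[(3-ethyl-4-iodo-1-phenylbut-3-en-1-yl)oxy]silane, via alkenylcopper species 10 (not isolated)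
Conditions: EtMgBr, CuBr·SMe2, Et2O/SMe2, −45 °C; then 9, −25 °C; then I2, THF, −40 to 0 °C
Reagents that add atoms: EtMgBr, CC[Mg]Br; I2, II
Why: Carbocupration of the terminal alkyne adds ethyl and copper syn (ethyl to the internal carbon, copper to the terminus), and iodinolysis with retention should give the vinyl iodide with iodine cis to ethyl.

Step 8
Reactants: 6 (S)-tert-butyldimethyl[(2-methylpent-3-yn-1-yl)oxy]silane; 11 (R,E)-triethyl[(3-ethyl-4-iodo-1-phenylbut-3-en-1-yl)oxy]silane
Product: 14 tert-butyl{[(2S,3E,5E,8R)-6-ethyl-2,4-dimethyl-8-phenyl-8-[(triethylsilyl)oxy]octa-3,5-dien-1-yl]oxy}dimethylsilane, via alkenylzirconocene chloride 12 (not isolated), via alkenylzinc chloride 13 (not isolated)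
Conditions: Cp2Zr(H)Cl, THF, 50 °C; then ZnCl2, THF, 0 °C; then 11, Pd(PPh3)4 (5 mol %), rt
Reagents that add atoms: none
Why: Syn hydrozirconation places zirconium on the less hindered, methyl-bearing alkyne carbon, and transmetalation to zinc followed by Negishi coupling with retention at both partners should give the (E,E)-diene.

Step 9
Reactants: 14 tert-butyl{[(2S,3E,5E,8R)-6-ethyl-2,4-dimethyl-8-phenyl-8-[(triethylsilyl)oxy]octa-3,5-dien-1-yl]oxy}dimethylsilane
Product: 15 (1R,3E,5E,7S)-8-[(tert-butyldimethylsilyl)oxy]-3-ethyl-5,7-dimethyl-1-phenylocta-3,5-dien-1-ol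
Conditions: PPTS (0.2 equiv), MeOH/CH2Cl2, 0 °C
Reagents that add atoms: none
Why: Mild acid methanolysis should cleave the triethylsilyl ether much faster than the primary tert-butyldimethylsilyl ether, freeing only the benzylic hydroxyl.

Step 10
Reactants: 16 (E)-but-2-enal; 17 2-ethylpropanedioic acid
Product: 18 (2E,4E)-2-ethylhexa-2,4-dienoic acid
Conditions: pyridine, piperidine (cat.), 95 °C
Reagents that add atoms: none
Why: Knoevenagel–Doebner condensation with decarboxylation should give the α-ethyl dienoic acid with the carboxyl group trans to the β-substituent.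

Step 11
Reactants: 18 (2E,4E)-2-ethylhexa-2,4-dienoic acid
Product: 19 (2E,4E)-6-bromo-2-ethylhexa-2,4-dienoic acid
Conditions: NBS, AIBN (cat.), PhCF3, 85 °C
Reagents that add atoms: NBS, O=C1CCC(=O)N1Br
Why: Wohl–Ziegler bromination should take place at the terminal methyl group, because hydrogen abstraction there gives the most delocalized radical (pentadienyl-type, extended by the carboxyl group).

Step 12
Reactants: 15 (1R,3E,5E,7S)-8-[(tert-butyldimethylsilyl)oxy]-3-ethyl-5,7-dimethyl-1-phenylocta-3,5-dien-1-ol; 19 (2E,4E)-6-bromo-2-ethylhexa-2,4-dienoic acid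
Product: 20 (1R,3E,5E,7S)-8-[(tert-butyldimethylsilyl)oxy]-3-ethyl-5,7-dimethyl-1-phenylocta-3,5-dien-1-yl (2E,4E)-6-bromo-2-ethylhexa-2,4-dienoate
Conditions: DIC, DMAP (0.1 equiv), CH2Cl2, 0 °C to rt
Reagents that add atoms: none
Why: Steglich esterification acylates the secondary alcohol with retention at the carbinol carbon, and at 0 °C with catalytic DMAP the allylic bromide should survive, as it does in carbodiimide esterifications of bromoacetic acid.

Step 13
Reactants: 20 (1R,3E,5E,7S)-8-[(tert-butyldimethylsilyl)oxy]-3-ethyl-5,7-dimethyl-1-phenylocta-3,5-dien-1-yl (2E,4E)-6-bromo-2-ethylhexa-2,4-dienoate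
Product: 21 (1R,3E,5E,7S)-3-ethyl-8-hydroxy-5,7-dimethyl-1-phenylocta-3,5-dien-1-yl (2E,4E)-6-bromo-2-ethylhexa-2,4-dienoate
Conditions: CSA (0.1 equiv), MeOH/CH2Cl2, 0 °C
Reagents that add atoms: none
Why: Acid-catalysed methanolysis removes the primary silyl ether without fluoride, which would displace the allylic bromide.

Step 14
Reactants: 21 (1R,3E,5E,7S)-3-ethyl-8-hydroxy-5,7-dimethyl-1-phenylocta-3,5-dien-1-yl (2E,4E)-6-bromo-2-ethylhexa-2,4-dienoate
Product: 22 (1R,3E,5E,7S)-3-ethyl-5,7-dimethyl-8-oxo-1-phenylocta-3,5-dien-1-yl (2E,4E)-6-bromo-2-ethylhexa-2,4-dienoate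
Conditions: Dess–Martin periodinane, NaHCO3, CH2Cl2, 0 °C
Reagents that add atoms: none
Why: Buffered Dess–Martin oxidation should give the α-methyl-β,γ-unsaturated aldehyde without epimerization or conjugation; it is used at once.

Step 15
Reactants: 22 (1R,3E,5E,7S)-3-ethyl-5,7-dimethyl-8-oxo-1-phenylocta-3,5-dien-1-yl (2E,4E)-6-bromo-2-ethylhexa-2,4-dienoate
Product: 25 tricyclic vinyl carbinol lactone (rings A B C; epimer mixture at the carbinol carbon and at the vinyl-bearing carbon), via allylchromium species 23 (not isolated), via macrocyclic triene lactone 24 (not isolated)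
Conditions: CrCl2 (8 equiv), THF (0.002 M, 22 added over 10 h), rt; then 60 °C, 12 h; then H2O
Reagents that add atoms: none
Why: Divalent chromium inserts into the allylic C–Br bond to give allylchromium species 23, which adds to the aldehyde through its γ-carbon (SE2′, chair-like six-membered transition state), forming the bond between the future ketone carbon and the future ethyl-bearing α-carbon and so closing the 13-membered (E,E,E)-triene lactone 24; on warming, the diene and the enoate of 24 combine in a transannular Diels–Alder reaction. The closest known reaction types are the intramolecular Nozaki–Hiyama allylation used for macrocyclization and the macrocyclization/transannular Diels–Alder cascades of 13- and 14-membered trienes. The macrocycle closes by carbonyl allylation at high dilution (13-membered ring, the aldehyde attacked exo), and rings A and B and the six-membered lactone ring C then close together in the suprafacial [4+2] event across the ring. The four ring stereocentres follow from the three E double bonds (the two ethyl groups cis, the carboxyl carbon cis to the lactone CH2, the two ring-fusion hydrogens trans) together with the endo placement of the ester carbonyl, which makes the lactone bridge cis-fused and the three-carbon bridge trans-fused; the absolute sense is set by the methyl-bearing allylic stereocentre (its hydrogen eclipses the diene to avoid 1,3-allylic strain, so the diene is attacked anti to the methyl group), reinforced by the equatorial phenyl group of the forming lactone. The carbinol and vinyl-bearing centres form as a mixture, which is of no consequence because the first is oxidized in step 17 and the second is equilibrated in step 18. The step needs γ- rather than α- or ε-attack of the allylchromium (normal for allylchromium reagents; the alternatives would give 15- or 11-membered rings), cyclization rather than oligomerization (slow addition) and one π-face of the diene (secured by the two resident stereocentres).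

Step 16
Reactants: 25 tricyclic vinyl carbinol lactone
Product: 26 tricyclic ethyl carbinol lactone
Conditions: H2 (1 atm), RhCl(PPh3)3 (5 mol %), benzene, rt
Reagents that add atoms: none
Why: Homogeneous hydrogenation with RhCl(PPh3)3 should reduce the monosubstituted vinyl group and leave the hindered trisubstituted ring alkene and the benzylic C–O bond intact.

Step 17
Reactants: 26 tricyclic ethyl carbinol lactone
Product: 27 tricyclic keto lactone (epimer mixture at the ethyl-bearing carbon)
Conditions: Dess–Martin periodinane, NaHCO3, CH2Cl2, rt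
Reagents that add atoms: none
Why: Dess–Martin oxidation converts both carbinol epimers into the same ketone; the trans ring fusion rules out translactonization onto the lactone carbonyl.

Step 18
Reactants: 27 tricyclic keto lactone
Product: 29 target acid (CNP0178058.1), via trimethylsilyl ester 28 (not isolated)
Conditions: TMSOTf, 2,6-lutidine, CH2Cl2, 0 °C to rt; then K2CO3, MeOH, rt; then aq. HCl to pH 3
Reagents that add atoms: none
Why: Proposed new method: silylation of the lactone carbonyl oxygen by TMSOTf should trigger heterolysis of the benzylic C–O bond to a secondary benzylic cation, which loses a proton from the only adjacent CH2 group to 2,6-lutidine (E1) and so gives the E-styryl group and silyl ester 28 irreversibly, after which K2CO3/MeOH cleaves the silyl ester and equilibrates both ketone α-centres to the all-trans arrangement; the closest known reaction type is the TMSOTf/2,6-lutidine cleavage of tert-butyl esters to silyl esters and isobutene.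

**Compound list**

1 | methyl (R)-3-hydroxy-2-methylpropanoate | OC[C@@H](C)C(=O)OC | starting material
2 | methyl (R)-3-[(tert-butyldimethylsilyl)oxy]-2-methylpropanoate | CC(C)(C)[Si](C)(C)OC[C@@H](C)C(=O)OC | intermediate
3 | (R)-3-[(tert-butyldimethylsilyl)oxy]-2-methylpropanal | CC(C)(C)[Si](C)(C)OC[C@@H](C)C=O | intermediate
4 | (S)-tert-butyl[(4,4-dibromo-2-methylbut-3-en-1-yl)oxy]dimethylsilane | CC(C)(C)[Si](C)(C)OC[C@@H](C)C=C(Br)Br | intermediate
5 | lithium alkynide of (S)-tert-butyldimethyl[(2-methylbut-3-yn-1-yl)oxy]silane | CC(C)(C)[Si](C)(C)OC[C@@H](C)C#C[Li] | intermediate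
6 | (S)-tert-butyldimethyl[(2-methylpent-3-yn-1-yl)oxy]silane | CC(C)(C)[Si](C)(C)OC[C@@H](C)C#CC | intermediate
7 | (S)-2-phenyloxirane ((S)-styrene oxide) | c1ccccc1[C@H]1CO1 | starting material
8 | (R)-1-phenylbut-3-yn-1-ol | C#CC[C@H](c1ccccc1)O | intermediate
9 | (R)-triethyl[(1-phenylbut-3-yn-1-yl)oxy]silane | C#CC[C@H](c1ccccc1)O[Si](CC)(CC)CC | intermediate
10 | alkenylcopper species (monovalent copper) from syn ethylcupration of 9, copper cis to ethyl | [Cu]/C=C(CC)/C[C@H](c1ccccc1)O[Si](CC)(CC)CC | intermediate
11 | (R,E)-triethyl[(3-ethyl-4-iodo-1-phenylbut-3-en-1-yl)oxy]silane | I/C=C(CC)/C[C@H](c1ccccc1)O[Si](CC)(CC)CC | intermediate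
12 | alkenylzirconocene chloride from syn hydrozirconation of 6, zirconium on the methyl-bearing carbon | CC(C)(C)[Si](C)(C)OC[C@@H](C)/C=C(C)/[Zr](Cl)(C1C=CC=C1)C1C=CC=C1 | intermediate
13 | alkenylzinc chloride from 12 | CC(C)(C)[Si](C)(C)OC[C@@H](C)/C=C(C)/[Zn]Cl | intermediate
14 | tert-butyl{[(2S,3E,5E,8R)-6-ethyl-2,4-dimethyl-8-phenyl-8-[(triethylsilyl)oxy]octa-3,5-dien-1-yl]oxy}dimethylsilane | CC(C)(C)[Si](C)(C)OC[C@@H](C)/C=C(C)/C=C(CC)/C[C@H](c1ccccc1)O[Si](CC)(CC)CC | intermediate
15 | (1R,3E,5E,7S)-8-[(tert-butyldimethylsilyl)oxy]-3-ethyl-5,7-dimethyl-1-phenylocta-3,5-dien-1-ol | CC(C)(C)[Si](C)(C)OC[C@@H](C)/C=C(C)/C=C(CC)/C[C@H](c1ccccc1)O | intermediate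
16 | (E)-but-2-enal | C/C=C/C=O | starting material
17 | 2-ethylpropanedioic acid (ethylmalonic acid) | CCC(C(=O)O)C(=O)O | starting material
18 | (2E,4E)-2-ethylhexa-2,4-dienoic acid | C/C=C/C=C(CC)/C(=O)O | intermediate
19 | (2E,4E)-6-bromo-2-ethylhexa-2,4-dienoic acid | BrC/C=C/C=C(CC)/C(=O)O | intermediate
20 | (1R,3E,5E,7S)-8-[(tert-butyldimethylsilyl)oxy]-3-ethyl-5,7-dimethyl-1-phenylocta-3,5-dien-1-yl (2E,4E)-6-bromo-2-ethylhexa-2,4-dienoate | CC(C)(C)[Si](C)(C)OC[C@@H](C)/C=C(C)/C=C(CC)/C[C@H](c1ccccc1)OC(=O)/C(CC)=C/C=C/CBr | intermediate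
21 | (1R,3E,5E,7S)-3-ethyl-8-hydroxy-5,7-dimethyl-1-phenylocta-3,5-dien-1-yl (2E,4E)-6-bromo-2-ethylhexa-2,4-dienoate | OC[C@@H](C)/C=C(C)/C=C(CC)/C[C@H](c1ccccc1)OC(=O)/C(CC)=C/C=C/CBr | intermediate
22 | (1R,3E,5E,7S)-3-ethyl-5,7-dimethyl-8-oxo-1-phenylocta-3,5-dien-1-yl (2E,4E)-6-bromo-2-ethylhexa-2,4-dienoate | O=C[C@@H](C)/C=C(C)/C=C(CC)/C[C@H](c1ccccc1)OC(=O)/C(CC)=C/C=C/CBr | intermediate
23 | allylchromium dichloride species (trivalent chromium) derived from 22 | O=C[C@@H](C)/C=C(C)/C=C(CC)/C[C@H](c1ccccc1)OC(=O)/C(CC)=C/C=C/C[Cr](Cl)Cl | intermediate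
24 | 13-membered (E,E,E)-triene lactone as its chromium alkoxide: ring = carbinol CH, vinyl-bearing CH, enoate CH=C(Et), C(=O)–O, CH(Ph), CH2, C(Et)=CH, C(Me)=CH, CH(Me); carbinol and vinyl-bearing carbons as epimer mixture | C=CC1/C=C(CC)/C(=O)O[C@@H](c2ccccc2)C/C(CC)=C/C(C)=C/[C@H](C)C1O[Cr](Cl)Cl | intermediate
25 | tricyclic vinyl carbinol lactone: ring A cyclopentane (CH–vinyl, CH–OH, CH–CH3 in sequence) trans-fused to ring B cyclohexene (ring methyl on the alkene carbon next to the fusion CH); ring C a cis-fused δ-lactone joining the two ethyl-bearing quaternary carbons through C(=O)–O–CH(Ph)–CH2, phenyl carbon (R); epimer mixture at CH–vinyl and CH–OH | C=CC1C(O)[C@@H](C)[C@@H]2C(C)=C[C@]3(CC)C[C@H](c4ccccc4)OC(=O)[C@]3(CC)[C@H]21 | intermediate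
26 | tricyclic ethyl carbinol lactone: as 25 with ethyl in place of vinyl | CCC1C(O)[C@@H](C)[C@@H]2C(C)=C[C@]3(CC)C[C@H](c4ccccc4)OC(=O)[C@]3(CC)[C@H]21 | intermediate
27 | tricyclic keto lactone: as 26 with the carbinol oxidized to the ring A ketone; epimer mixture at the ethyl-bearing α-carbon | CCC1C(=O)[C@@H](C)[C@@H]2C(C)=C[C@]3(CC)C[C@H](c4ccccc4)OC(=O)[C@]3(CC)[C@H]21 | intermediate
28 | trimethylsilyl ester of the target acid (ethyl-bearing α-carbon not yet equilibrated) | CCC1C(=O)[C@@H](C)[C@@H]2C(C)=C[C@@](/C=C/c3ccccc3)(CC)[C@](CC)(C(=O)O[Si](C)(C)C)[C@H]21 | intermediate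
29 | CNP0178058.1: trans-fused hydrindenone acid with 2-ethyl and 5-methyl groups on the cyclopentanone (both trans to their ring-fusion neighbours), ring methyl on the cyclohexene, and cis E-styryl/CO2H on the two vicinal ethyl-bearing quaternary carbons | CC[C@@H]1C(=O)[C@@H](C)[C@@H]2C(C)=C[C@@](/C=C/c3ccccc3)(CC)[C@](CC)(C(=O)O)[C@H]21 | target

**Summary**

Total step count: 18. Longest linear sequence: 13 steps (steps 1–4, 8, 9, 12–18).

Steps most likely to fail:

1. Step 18 (proposed new method). Ionization of the benzylic lactone may be too slow, or the benzylic cation may be captured (re-closure, or attack by the enol form of the ketone) instead of losing a proton. Fallback with known chemistry, from 27 back to 29: saponification (LiOH, THF/MeOH/H2O, 60 °C; the α-centres equilibrate under these conditions) would give the lithium hydroxy carboxylate F1, which is not acidified. Alkylation with allyl bromide (DMF, rt) would give the hydroxy allyl ester F2. Dehydration of the benzylic alcohol with Martin sulfurane (CH2Cl2, rt), where only the neighbouring CH2 carries hydrogens, would give the styryl allyl ester F3. Deallylation with Pd(PPh3)4 and morpholine (THF, rt) would then give 29.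

2. Step 15 (key step). The allylation may oligomerize or go through the α- or ε-carbon, and the transannular cycloaddition may take the alternative transition state (cis-fused ring A, trans-fused lactone) or the other diene face. Fallback that builds ring B first and closes ring A by a radical, from 15 and 18 back to 27: Steglich esterification (DIC, DMAP, CH2Cl2) would give the triene ester F4. Intramolecular Diels–Alder reaction through the lactone tether (toluene, BHT, 160 °C, sealed tube) would give the bicyclic lactone F5, with the (E)-propenyl group and the silyloxypropyl side chain trans on ring B. Desilylation (TBAF, THF) would give the primary alcohol F6. Oxidation (TEMPO, PhI(OAc)2; then NaClO2, NaH2PO4, 2-methylbut-2-ene) would give the carboxylic acid F7. Treatment with (PhSe)2 and PBu3 (CH2Cl2) would give the Se-phenyl selenoester F8. Bu3SnH/AIBN (benzene, 80 °C, slow addition) would then close ring A by 5-exo-trig acyl radical cyclization onto the propenyl group, giving 27.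

3. Step 11. Hydrogen abstraction may occur at the CH2 of the α-ethyl group, or bromine may add ionically to the diene acid. Fallback that avoids radical bromination, from 17 back to 19: Knoevenagel–Doebner condensation of 17 with acrolein (C=CC=O; pyridine, piperidine cat., 90 °C) would give (E)-2-ethylpenta-2,4-dienoic acid F9. Cross-metathesis of its terminal alkene with allyl bromide (second-generation Hoveyda–Grubbs catalyst, CH2Cl2, 40 °C) would give 19.

**Further compounds**

F1 | step 18 | lithium salt of the ring-opened hydroxy acid (benzylic alcohol on the CH2CH(OH)Ph arm, all-trans ketone) | CC[C@@H]1C(=O)[C@@H](C)[C@@H]2C(C)=C[C@@](C[C@@H](O)c3ccccc3)(CC)[C@](CC)(C(=O)[O-])[C@H]21.[Li+]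
F2 | step 18 | allyl ester of the ring-opened hydroxy acid | CC[C@@H]1C(=O)[C@@H](C)[C@@H]2C(C)=C[C@@](C[C@@H](O)c3ccccc3)(CC)[C@](CC)(C(=O)OCC=C)[C@H]21
F3 | step 18 | allyl ester of the target acid | CC[C@@H]1C(=O)[C@@H](C)[C@@H]2C(C)=C[C@@](/C=C/c3ccccc3)(CC)[C@](CC)(C(=O)OCC=C)[C@H]21
F4 | step 15 | (1R,3E,5E,7S)-8-[(tert-butyldimethylsilyl)oxy]-3-ethyl-5,7-dimethyl-1-phenylocta-3,5-dien-1-yl (2E,4E)-2-ethylhexa-2,4-dienoate | CC(C)(C)[Si](C)(C)OC[C@@H](C)/C=C(C)/C=C(CC)/C[C@H](c1ccccc1)OC(=O)/C(CC)=C/C=C/C
F5 | step 15 | bicyclic lactone: ring B cis-fused to the phenyl δ-lactone, with (E)-propenyl and 1-(silyloxy)propan-2-yl groups trans on adjacent ring carbons | CC(C)(C)[Si](C)(C)OC[C@@H](C)[C@@H]2C(C)=C[C@]3(CC)C[C@H](c4ccccc4)OC(=O)[C@]3(CC)[C@H]2/C=C/C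
F6 | step 15 | primary alcohol from F5 | OC[C@@H](C)[C@@H]2C(C)=C[C@]3(CC)C[C@H](c4ccccc4)OC(=O)[C@]3(CC)[C@H]2/C=C/C
F7 | step 15 | carboxylic acid from F6 | OC(=O)[C@@H](C)[C@@H]2C(C)=C[C@]3(CC)C[C@H](c4ccccc4)OC(=O)[C@]3(CC)[C@H]2/C=C/C
F8 | step 15 | Se-phenyl selenoester of F7 | O=C([Se]c1ccccc1)[C@@H](C)[C@@H]2C(C)=C[C@]3(CC)C[C@H](c4ccccc4)OC(=O)[C@]3(CC)[C@H]2/C=C/C
F9 | step 11 | (E)-2-ethylpenta-2,4-dienoic acid | C=C/C=C(CC)/C(=O)O
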